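**Compound numbering.** Compounds are numbered 1–24 in the order in which they appear in the steps. Ring atoms carry germacrane numbers throughout: C1=C10 (methyl on C10), C4=C5 (C15 on C4), C6 (OH), C7 (isopropyl), C8 (OAc), C9.

## Analysis of the target

Target 24 has a single ten-membered carbocycle with two trisubstituted alkenes, C1=C10 and C4=C5, both trans within the ring and arranged as a 1,5-diene. C4=C5 is Z by the sequence rule only because the C15 acyloxymethyl group outranks C3. Three contiguous stereocentres sit at C6 (free hydroxyl, S), C7 (isopropyl, S) and C8 (acetate, S). On the ring the C6 hydroxyl and the isopropyl group are cis and the C8 acetate is trans to both, so the C6 and C8 oxygens are 1,3-anti. The three oxygens are all different: a free allylic secondary alcohol, a secondary acetate and a primary allylic angelate. The angelate isomerises easily to the tiglate under nucleophilic or basic acylation conditions, and the 1,3-diol monoacetate can suffer acyl migration. The cyclodeca-1,5-diene undergoes transannular cyclisation with acid and Cope rearrangement on strong heating. The hard part is closing a strained ten-membered ring with two trans alkenes of defined geometry while setting a stereotriad in a conformationally mobile ring. The strategy rests on one feature: the C6 carbinol is separated from the vinylic C10 by C7–C8–C9. Joining C6 to C9 on paper gives a cyclobutanol (C6–C7–C8–C9) that holds C7 and C8 as a trans pair, and opening it at C6–C9 while C9 is coupled to C10 returns the ring with C6 as a ketone β to the C8 oxygen.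

## Retrosynthetic reasoning

**24 to 23.** The C6–H bond and the acetyl C–O bond on the C8 oxygen are cut together, which leads back to the β-hydroxy enone 23. This is the retron of an Evans–Tishchenko reduction. It avoids any selective acetylation among hydroxyl groups and sets C6 from C8 through a cyclic hydride transfer. The forward step must reduce 1,2 rather than 1,4 and leave the angelate alone.

**23 to 22.** The ester C–O bond at C15 is cut to give the keto diol 22. The primary allylic hydroxyl is far less hindered than the C8 hydroxyl, which sits next to the isopropyl-bearing carbon, so the acylation can be selective. Placing the angelate late keeps it away from organometallic reagents and from the palladium step.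

**22 to 21.** Both O–Si bonds are cut to give the bis-silyl ether 21. Silyl ethers carry the C8 and C15 oxygens through the organolithium, zirconium and palladium chemistry and come off together under buffered fluoride.

**21 to 20.** The C9–C10 bond is cut and the C6–C9 bond is re-formed on paper, giving the 1-alkenylcyclobutanol 20 with an (E)-alkenyl iodide at C10. This is chosen because the ketone carbon and the alkenyl carbon are 1,4-related, the pattern left by ring-opening coupling of a tertiary cyclobutanol. The gain is that ring strain helps pay for the macrocyclisation, both alkenes arrive with fixed geometry, and C7 and C8 are carried in as a simple trans-disubstituted four-membered ring. The forward reaction must break C6–C9 and not C6–C7, and must keep both alkene geometries.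

**20 to 18.** The C10–I bond is cut to give the 2-alkyne 18. An alkyne survives the organolithium step that builds the cyclobutanol, whereas a second alkenyl iodide would not. Syn hydrometalation toward the methyl end followed by iodinolysis gives exactly the needed (E)-iodide.

**18 to 8 and 15.** The C5–C6 bond is cut to give cyclobutanone 8 and alkenyl iodide 15. This is the convergent point. The configuration created at C6 does not matter, because C6 becomes a carbonyl group in 21.

**15 to 14 to 10 and 11 (10 from 9).** The O–Si bond of 15 is cut to give 14. In 14 the C3–C4 bond and the C5–I bond are cut, giving propargyl alcohol 11 and the Grignard reagent 12 made from bromide 10, itself from alcohol 9. Anti carbomagnesiation through the chelate 13 puts the metal, and later C6, cis to C15, which is the geometry of C4=C5 in 24.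

**8 to 7 to 6 to 5 to 1 and 2.** The silyl ether 8 comes from alcohol 7, which is one enantiomer of the racemate 6, made from benzyl ether 5. In 5 the C6–C9 and C7–C8 bonds are cut as a ketene–enol ether [2+2] cycloaddition of ketene 3 (from 1) with 2. The cis adduct 4 is equilibrated to trans 5. The benzyl group is chosen because it can be removed by hydrogenolysis before any alkene is present. The resolution is placed at 6 because a secondary alcohol is what a lipase resolves.

## Alternatives that were turned down

**Alternative 1: silicon-tethered ring-closing metathesis at C4=C5.**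
- Disconnection: C4=C5, with the C6 and C15 oxygens joined by a di-isopropylsilylene bridge.
- Forward key step: the second-generation Grubbs catalyst joins the C4 methylidene and the C6 vinyl group of the thirteen-membered silaketal A1. This closes a seven-membered dioxasilepine and with it the ten-membered carbocycle A2.
- For: the small silicon-containing ring forces C15 and C6 to be cis on the new alkene. C6 and the C8 acetate are in place before ring closure, so only removal of silicon and angeloylation remain.
- Against: A1 needs an open-chain precursor that already carries the whole C6/C7/C8 triad and the (E)-C1=C10 alkene, which means a long linear aldol-type sequence. The metathesis must form a trisubstituted alkene from a 1,1-disubstituted partner across a strained medium ring. Closure of the thirteen-membered silaketal competes with oligomeric silylation.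
- Comparison: this route is stronger after the ring closure (no redox or stereochemical work at C6) and uses an established reaction class. The chosen route offers a much shorter path to its precursor and stereocentres that come from a four-membered ring rather than from acyclic control.

**Alternative 2: [2,3]-Wittig ring contraction forming C6–C7.**
- Disconnection: C6–C7, traced back to a thirteen-membered propargylic allylic ether.
- Forward key step: n-BuLi deprotonates the propargylic C6 of A3. The [2,3] shift forms C6–C7, breaks the O–C12 bond and gives the ten-membered cycloalkynol A4 with the C6 hydroxyl and a C7 isopropenyl group.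
- For: the large ether ring is easy to close. The contraction is precedented for ten-membered carbocycles and creates C6 and C7 in the ring-forming step. In the open-chain series a (Z)-allylic unit gives the syn relationship needed here.
- Against: A4 is still far from 24. The C4≡C5 alkyne must become a trisubstituted alkene carrying C15. The isopropenyl group must be reduced in the presence of C1=C10. The protecting group on the C8 oxygen must be exchanged for acetate. Deprotonation can also occur at the allylic side of the ether oxygen, and the absolute sense of the shift rests on C8 alone.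
- Comparison: the ring-forming event is better precedented than in the chosen route. The chosen route needs three steps after ring closure, against many here, and delivers both alkenes already correct.

**Alternative 3: anionic oxy-Cope ring expansion of a cyclohexanol template.**
- Disconnection: C2–C3, with the C5–C10 bond of a six-membered template broken in the same step.
- Forward key step: KH with 18-crown-6 triggers the [3,3] shift of the 1,2-dialkenylcyclohexanol A5. The resulting C10 enolate is trapped with PhNTf2 to give the ten-membered dienyl triflate A6. The C10 methyl group would then come from a cross-coupling.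
- For: this is the best-precedented entry to (E,E)-cyclodecadienes. A chair transition state sets both alkene geometries, and the enolate is trapped regiospecifically.
- Against: A5 is a cyclohexanol with five stereocentres, four of them contiguous, and would take a long sequence to build. The C8 alkoxy group is β to the carbonyl that the enolate represents, so any enolate equilibration invites elimination. After the key step a methylation and several protecting-group changes at C6, C8 and C15 are still needed.
- Comparison: its key step is more certain than the chosen one. The chosen route concentrates the stereochemical work in a two-stereocentre cyclobutanone made in four steps, and the whole route is far shorter.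

Key step: step 10

Assumption: in step 3 the lipase is taken to acetylate the (3R)-carbinol faster (larger flank C2, smaller flank C4), so that the (2R,3S)-alcohol 7 is the recovered fraction.

## Route

Step 1
Reactants: 1 isovaleryl chloride (3-methylbutanoyl chloride); 2 benzyl vinyl ether
Product: 5 rac-(2R,3S)-3-(benzyloxy)-2-(propan-2-yl)cyclobutan-1-one (trans), via isopropylketene 3 (not isolated), via cis cycloadduct 4 (not isolated)
Conditions: 2 (4 equiv), Et3N, MeCN, reflux, slow addition of 1; then DBU (cat.), CH2Cl2, 0 °C to rt
Reagents that add atoms: none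
Why: Dehydrochlorination of 1 gives the ketene, which undergoes a regioselective [2+2] cycloaddition with the enol ether (its CH2 terminus bonds to the ketene carbonyl carbon), so the ether oxygen ends on the carbon next to the isopropyl-bearing one. The kinetically favoured cis adduct 4 is equilibrated through its enol to the less crowded trans isomer 5, which fixes the C7/C8 relative configuration.

Step 2
Reactants: 5 rac-(2R,3S)-3-(benzyloxy)-2-(propan-2-yl)cyclobutan-1-one
Product: 6 rac-(2R,3S)-3-hydroxy-2-(propan-2-yl)cyclobutan-1-one
Conditions: H2 (1 atm), Pd/C, EtOAc, rt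
Reagents that add atoms: none
Why: Hydrogenolysis of the benzyl ether is done while the molecule has no alkene. The neutral medium leaves the cyclobutanone and the β-hydroxy ketone untouched.

Step 3
Reactants: 6 rac-(2R,3S)-3-hydroxy-2-(propan-2-yl)cyclobutan-1-one
Product: 7 (2R,3S)-3-hydroxy-2-(propan-2-yl)cyclobutan-1-one
Conditions: vinyl acetate, Candida antarctica lipase B (immobilised), t-BuOMe, 30 °C, stopped just past half conversion; chromatography
Reagents that add atoms: none
Why: Lipase-catalysed kinetic resolution by irreversible transesterification. The enzyme should acetylate the (3R)-alcohol and leave the (2R,3S)-alcohol, which sets the absolute configuration of C7 and C8; the acetate of the other enantiomer is removed by chromatography.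

Step 4
Reactants: 7 (2R,3S)-3-hydroxy-2-(propan-2-yl)cyclobutan-1-one
Product: 8 (2R,3S)-3-{[tert-butyl(dimethyl)silyl]oxy}-2-(propan-2-yl)cyclobutan-1-one
Conditions: TBSCl, imidazole, DMF, 0 °C to rt
Reagents that add atoms: tert-butyldimethylsilyl chloride, CC(C)(C)[Si](C)(C)Cl
Why: Silylation of a secondary alcohol under a base too weak for retro-aldol opening. The trans arrangement is the thermodynamic one, so C2 is not at risk.

Step 5
Reactants: 9 pent-3-yn-1-ol
Product: 10 5-bromopent-2-yne
Conditions: CBr4, PPh3, CH2Cl2, 0 °C
Reagents that add atoms: carbon tetrabromide, BrC(Br)(Br)Br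
Why: Appel bromination of a primary alcohol; the internal alkyne is inert.

Step 6
Reactants: 10 5-bromopent-2-yne; 11 propargyl alcohol (prop-2-yn-1-ol)
Product: 14 (2Z)-3-iodo-2-(pent-3-yn-1-yl)prop-2-en-1-ol, via pent-3-yn-1-ylmagnesium bromide 12 (not isolated), via magnesium chelate 13 (not isolated)
Conditions: Mg, THF, rt to 40 °C (2.3 equiv of 12); then 11, CuI (10 mol %), THF/Et2O, −20 °C to rt; then I2, THF, −40 to 0 °C
Reagents that add atoms: iodine, II
Why: Copper-catalysed carbomagnesiation of the propargylic alkoxide is an anti addition that places the alkyl group on the internal carbon and magnesium on the terminal carbon, held in a five-membered chelate. Iodinolysis with retention gives the iodide cis to the hydroxymethyl group, which fixes the C4=C5 geometry (C15 cis to the future C6).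

Step 7
Reactants: 14 (2Z)-3-iodo-2-(pent-3-yn-1-yl)prop-2-en-1-ol
Product: 15 tert-butyl{[(2Z)-3-iodo-2-(pent-3-yn-1-yl)prop-2-en-1-yl]oxy}dimethylsilane
Conditions: TBSCl, imidazole, CH2Cl2, 0 °C to rt
Reagents that add atoms: tert-butyldimethylsilyl chloride, CC(C)(C)[Si](C)(C)Cl
Why: Standard silylation of a primary allylic alcohol; it removes the acidic proton before the organolithium step.

Step 8
Reactants: 15 tert-butyl{[(2Z)-3-iodo-2-(pent-3-yn-1-yl)prop-2-en-1-yl]oxy}dimethylsilane; 8 (2R,3S)-3-{[tert-butyl(dimethyl)silyl]oxy}-2-(propan-2-yl)cyclobutan-1-one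
Product: 18 (1R,2R,3S)-3-{[tert-butyl(dimethyl)silyl]oxy}-1-[(1Z)-2-({[tert-butyl(dimethyl)silyl]oxy}methyl)hept-1-en-5-yn-1-yl]-2-(propan-2-yl)cyclobutan-1-ol, via alkenyllithium 16 (not isolated), via alkenylcerium dichloride 17 (not isolated)
Conditions: 15 (1.3 equiv), t-BuLi (2.6 equiv), Et2O, −78 °C; CeCl3 (anhydrous), THF, −78 °C; then 8, −78 to −40 °C
Reagents that add atoms: none
Why: Iodine–lithium exchange keeps the alkene geometry at −78 °C. The organocerium reagent is nucleophilic but weakly basic, so 1,2-addition should win over enolisation of the cyclobutanone, whose enolate could expel the β-silyloxy group. Attack anti to the neighbouring isopropyl group should give mainly the C6 epimer drawn, and either epimer serves because C6 later becomes a carbonyl group.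

Step 9
Reactants: 18 the cyclobutanol alkyne
Product: 20 (1R,2R,3S)-3-{[tert-butyl(dimethyl)silyl]oxy}-1-[(1Z,5E)-2-({[tert-butyl(dimethyl)silyl]oxy}methyl)-6-iodohepta-1,5-dien-1-yl]-2-(propan-2-yl)cyclobutan-1-ol, via alkenylzirconocene chloride 19 (not isolated)
Conditions: Cp2Zr(H)Cl (3.5 equiv), THF, rt to 45 °C; then I2, THF, −78 °C; aq. Na2S2O3
Reagents that add atoms: iodine, II
Why: Hydrozirconation is a syn addition, and with excess reagent and gentle warming the regioisomers equilibrate toward zirconium on the less hindered methyl-bearing C10. Iodinolysis with retention then gives the (E)-iodide with iodine trans to the chain. The first equivalent of reagent is consumed by the hydroxyl group, and the trisubstituted C4=C5 alkene is too hindered to react.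

Step 10
Reactants: 20 the 1-alkenylcyclobutanol with the tethered (E)-alkenyl iodide
Product: 21 (2Z,6E,9S,10R)-9-{[tert-butyl(dimethyl)silyl]oxy}-3-({[tert-butyl(dimethyl)silyl]oxy}methyl)-7-methyl-10-(propan-2-yl)cyclodeca-2,6-dien-1-one (ten-membered C6 enone)
Conditions: Pd(OAc)2 (10 mol %), XPhos (20 mol %), Cs2CO3 (2 equiv), toluene, 80 °C; 20 added by syringe pump over 10 h, final 0.002 M
Reagents that add atoms: none
Why: Proposed new method: zerovalent palladium, formed from Pd(OAc)2 and the phosphine before the substrate is admitted, should insert into the C10–I bond with retention; the carbonate should then replace iodide by the tertiary C6 alkoxide, and β-carbon elimination, driven by release of cyclobutane strain, should break C6–C9 to leave the C6 ketone and a primary alkyl(alkenyl)palladium species whose C(sp3)–C(sp2) reductive elimination forms C9–C10. The closest known reaction type is the palladium-catalysed ring-opening arylation and alkenylation of tertiary cyclobutanols with aryl and alkenyl halides, known between two molecules and for small fused rings but not for a ten-membered ring. The ten-membered carbocycle is closed by reductive elimination from an eleven-membered palladacycle, reached through a nine-membered oxapalladacycle; the long Pd–O and Pd–C bonds and slow addition at high dilution are counted on to let this intramolecular path win over chain growth. No stereocentre is formed: C7 and C8 pass unchanged from the cyclobutane into the ring and the C6 stereocentre is erased, so both C6 epimers of 20 converge. The step needs cleavage of C6–C9 and not C6–C7, which the preference of palladium for the less substituted primary carbon over the isopropyl-bearing one should secure, and it needs retention of both alkene geometries, which oxidative addition and reductive elimination at an alkenyl carbon provide. Because palladium on C10 is trans to the C1–C2 tether, insertion of the C4=C5 alkene would have to form a five- or six-membered ring containing a trans double bond and is excluded. The bulky, electron-rich biaryl phosphine is chosen to make reductive elimination faster than β-hydride or β-silyloxy elimination at C8, and the insoluble carbonate in toluene at 80 °C is chosen to spare the C7 stereocentre and the β-silyloxy ketone and to stay below the temperature of Cope rearrangement of the cyclodeca-1,5-diene.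

Step 11
Reactants: 21 the bis-silylated ten-membered enone
Product: 22 (2Z,6E,9S,10R)-9-hydroxy-3-(hydroxymethyl)-7-methyl-10-(propan-2-yl)cyclodeca-2,6-dien-1-one
Conditions: HF·pyridine, pyridine, THF, 0 °C to rt
Reagents that add atoms: none
Why: Fluoride cleaves both silyl ethers under pyridine-buffered conditions. This avoids acid-promoted transannular cyclisation of the diene and base-promoted retro-aldol cleavage or dehydration of the β-hydroxy ketone.

Step 12
Reactants: 22 the keto diol
Product: 23 [(1Z,4R,5S,7E)-5-hydroxy-7-methyl-3-oxo-4-(propan-2-yl)cyclodeca-1,7-dien-1-yl]methyl (2Z)-2-methylbut-2-enoate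
Conditions: angelic acid, 2,4,6-trichlorobenzoyl chloride, Et3N, toluene, rt; then 22, rt to 50 °C (no DMAP)
Reagents that add atoms: angelic acid ((2Z)-2-methylbut-2-enoic acid), C/C=C(/C)C(=O)O
Why: Esterification through the mixed anhydride (Yamaguchi-type activation) without a nucleophilic catalyst, conditions under which the Z acid should not isomerise to the E acid. The unhindered primary allylic hydroxyl should react well before the C8 hydroxyl, which is flanked by the isopropyl-bearing carbon.

Step 13
Reactants: 23 the β-hydroxy enone angelate
Product: 24 [(1Z,3S,4S,5S,7E)-5-(acetyloxy)-3-hydroxy-7-methyl-4-(propan-2-yl)cyclodeca-1,7-dien-1-yl]methyl (2Z)-2-methylbut-2-enoate (target)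
Conditions: SmI2 (0.3 equiv) premixed with CH3CHO (10 equiv) in THF until decolourised; then 23, −10 °C
Reagents that add atoms: acetaldehyde, CC=O
Why: Evans–Tishchenko reduction: the C8 hydroxyl forms a hemiacetal with the aldehyde, trivalent samarium binds this hemiacetal and the ketone oxygen, and hydride is transferred within a six-membered transition state. This sets C6 anti to C8 (6S), reduces only 1,2, and leaves the C8 oxygen as its acetate. Premixing ensures that no divalent samarium meets the γ-acyloxy enone.

## Compound list

1 | isovaleryl chloride (3-methylbutanoyl chloride) | CC(C)CC(Cl)=O | starting material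
2 | benzyl vinyl ether | C=COCc1ccccc1 | starting material
3 | isopropylketene (3-methylbut-1-en-1-one) | CC(C)C=C=O | intermediate (not isolated)
4 | rac-(2R,3R)-3-(benzyloxy)-2-(propan-2-yl)cyclobutan-1-one (cis; racemate, one enantiomer drawn) | O=C1[C@H](C(C)C)[C@H](OCc2ccccc2)C1 | intermediate (not isolated)
5 | rac-(2R,3S)-3-(benzyloxy)-2-(propan-2-yl)cyclobutan-1-one (trans; racemate, one enantiomer drawn) | O=C1[C@H](C(C)C)[C@@H](OCc2ccccc2)C1 | intermediate
6 | rac-(2R,3S)-3-hydroxy-2-(propan-2-yl)cyclobutan-1-one (racemate, one enantiomer drawn) | O=C1[C@H](C(C)C)[C@@H](O)C1 | intermediate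
7 | (2R,3S)-3-hydroxy-2-(propan-2-yl)cyclobutan-1-one | O=C1[C@H](C(C)C)[C@@H](O)C1 | intermediate
8 | (2R,3S)-3-{[tert-butyl(dimethyl)silyl]oxy}-2-(propan-2-yl)cyclobutan-1-one | O=C1[C@H](C(C)C)[C@@H](O[Si](C)(C)C(C)(C)C)C1 | intermediate
9 | pent-3-yn-1-ol | CC#CCCO | starting material
10 | 5-bromopent-2-yne | CC#CCCBr | intermediate
11 | propargyl alcohol (prop-2-yn-1-ol) | C#CCO | starting material
12 | pent-3-yn-1-ylmagnesium bromide | CC#CCC[Mg]Br | intermediate (not isolated)
13 | 4-(pent-3-yn-1-yl)-2,5-dihydro-1,2-oxamagnesole (cyclic alkenylmagnesium alkoxide) | CC#CCCC1=C[Mg]OC1 | intermediate (not isolated)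
14 | (2Z)-3-iodo-2-(pent-3-yn-1-yl)prop-2-en-1-ol | I/C=C(/CCC#CC)CO | intermediate
15 | tert-butyl{[(2Z)-3-iodo-2-(pent-3-yn-1-yl)prop-2-en-1-yl]oxy}dimethylsilane | I/C=C(/CCC#CC)CO[Si](C)(C)C(C)(C)C | intermediate
16 | [(1Z)-2-({[tert-butyl(dimethyl)silyl]oxy}methyl)hept-1-en-5-yn-1-yl]lithium | [Li]/C=C(/CCC#CC)CO[Si](C)(C)C(C)(C)C | intermediate (not isolated)
17 | [(1Z)-2-({[tert-butyl(dimethyl)silyl]oxy}methyl)hept-1-en-5-yn-1-yl]cerium dichloride | Cl[Ce](Cl)/C=C(/CCC#CC)CO[Si](C)(C)C(C)(C)C | intermediate (not isolated)
18 | (1R,2R,3S)-3-{[tert-butyl(dimethyl)silyl]oxy}-1-[(1Z)-2-({[tert-butyl(dimethyl)silyl]oxy}methyl)hept-1-en-5-yn-1-yl]-2-(propan-2-yl)cyclobutan-1-ol | O[C@]1(/C=C(\CO[Si](C)(C)C(C)(C)C)CCC#CC)[C@H](C(C)C)[C@@H](O[Si](C)(C)C(C)(C)C)C1 | intermediate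
19 | C10 alkenylzirconocene chloride of 18, with the C6 oxygen bound to a second zirconocene chloride | Cl[Zr](C2C=CC=C2)(C2C=CC=C2)O[C@]1(/C=C(\CO[Si](C)(C)C(C)(C)C)CC/C=C(C)/[Zr](Cl)(C2C=CC=C2)C2C=CC=C2)[C@H](C(C)C)[C@@H](O[Si](C)(C)C(C)(C)C)C1 | intermediate (not isolated)
20 | (1R,2R,3S)-3-{[tert-butyl(dimethyl)silyl]oxy}-1-[(1Z,5E)-2-({[tert-butyl(dimethyl)silyl]oxy}methyl)-6-iodohepta-1,5-dien-1-yl]-2-(propan-2-yl)cyclobutan-1-ol | O[C@]1(/C=C(\CO[Si](C)(C)C(C)(C)C)CC/C=C(C)/I)[C@H](C(C)C)[C@@H](O[Si](C)(C)C(C)(C)C)C1 | intermediate
21 | (2Z,6E,9S,10R)-9-{[tert-butyl(dimethyl)silyl]oxy}-3-({[tert-butyl(dimethyl)silyl]oxy}methyl)-7-methyl-10-(propan-2-yl)cyclodeca-2,6-dien-1-one | CC(C)(C)[Si](C)(C)OC/C1=C\C(=O)[C@H](C(C)C)[C@@H](O[Si](C)(C)C(C)(C)C)C/C(C)=C/CC1 | intermediate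
22 | (2Z,6E,9S,10R)-9-hydroxy-3-(hydroxymethyl)-7-methyl-10-(propan-2-yl)cyclodeca-2,6-dien-1-one | OC/C1=C\C(=O)[C@H](C(C)C)[C@@H](O)C/C(C)=C/CC1 | intermediate
23 | [(1Z,4R,5S,7E)-5-hydroxy-7-methyl-3-oxo-4-(propan-2-yl)cyclodeca-1,7-dien-1-yl]methyl (2Z)-2-methylbut-2-enoate | C/C=C(/C)C(=O)OC/C1=C\C(=O)[C@H](C(C)C)[C@@H](O)C/C(C)=C/CC1 | intermediate
24 | [(1Z,3S,4S,5S,7E)-5-(acetyloxy)-3-hydroxy-7-methyl-4-(propan-2-yl)cyclodeca-1,7-dien-1-yl]methyl (2Z)-2-methylbut-2-enoate | C/C=C(/C)C(=O)OC/C1=C\[C@H](O)[C@H](C(C)C)[C@@H](OC(C)=O)C/C(C)=C/CC1 | target

## Step count and least certain steps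

Total step count: 13. Longest linear sequence: 10 steps (steps 1–4, then 8–13).

**Step 10 (key step, proposed new method).**
- What may go wrong: the intramolecular exchange of iodide for the C6 alkoxide may be slow, because the nine-membered oxapalladacycle must hold two trans alkenes. The alkenylpalladium iodide would then be consumed by intermolecular coupling (chain growth) or by reduction of the C–I bond. After ring opening, β-hydride or β-silyloxy elimination at C8 may outrun reductive elimination. The product may lose silanol from the β-silyloxy ketone or epimerise at C7 under the base.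
- Fallback (known chemistry; the ring is closed at C5–C6 by a Nozaki–Hiyama–Kishi reaction; it sets out from propargyl alcohol 11 and rejoins the route at 21): But-3-yn-1-ol is protected as 1-[(but-3-yn-1-yloxy)methyl]-4-methoxybenzene F1. Zirconium-catalysed carboalumination (Me3Al, Cp2ZrCl2), conversion to the alanate with n-BuLi and opening of ethylene oxide would give the (E)-homoallylic alcohol F2, which already holds C8–C10, C1–C3 and the C1=C10 geometry. Appel bromination gives the bromide F3. Its Grignard reagent is added under CuI catalysis to the magnesium alkoxide of 11 (pre-formed with i-PrMgCl), and the chelate is iodinated as in step 6 to give the (Z)-iodo allylic alcohol F4, which is silylated to the silyl ether F5. DDQ frees the C8 alcohol F6, and buffered Dess–Martin oxidation gives the β,γ-unsaturated aldehyde F7, used at once. A boron-mediated Evans syn-aldol reaction with purchased (R)-4-benzyl-3-(3-methylbutanoyl)oxazolidin-2-one (Bu2BOTf, i-Pr2NEt, −78 °C) sets C7 and C8 in the aldol adduct F8. Silylation (TBSOTf, 2,6-lutidine) gives the silyl ether F9, LiBH4 removes the auxiliary to give the primary alcohol F10, and Dess–Martin oxidation gives the C6 aldehyde F11. CrCl2 with catalytic NiCl2 in DMSO at high dilution closes C5–C6 to the ten-membered allylic alcohol F12 (both C6 epimers), and Dess–Martin oxidation converges on 21.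

**Step 9.**
- What may go wrong: incomplete regiocontrol of the hydrozirconation, because the two alkyne substituents differ only as methyl against a primary chain. On the iodine quench, iodonium attack on the C4=C5 alkene next to the cyclobutanol could trigger a ring-expanding 1,2-shift.
- Fallback (the hydrometalation is moved ahead of the fragment union; it sets out from 15 and rejoins the route at 21): 15 itself is hydrozirconated (Cp2Zr(H)Cl, THF, 45 °C) and quenched with N-bromosuccinimide to give tert-butyl{[(2Z,5E)-6-bromo-2-(iodomethylidene)hept-5-en-1-yl]oxy}dimethylsilane F13. At this stage there is neither a free hydroxyl nor an alkenylcyclobutanol, and a regioisomer can be removed cheaply. n-BuLi at −78 °C exchanges only the alkenyl iodide. Transmetalation to cerium and addition to 8 as in step 8 would give the alkenyl bromide analogue of 20 F14, which is submitted to the conditions of step 10 to give 21.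

**Step 13.**
- What may go wrong: the macrocycle may not allow the chair-like hydride transfer, which would erode the anti selectivity. The free β-hydroxy enone may undergo retro-aldol cleavage or transannular oxa-Michael addition of the C8 hydroxyl to C4 under the Lewis acid. Traces of divalent samarium could reduce the γ-acyloxy enone.
- Fallback (acetate first, then reagent-controlled reduction; from 23 to 24): acetylation of the C8 hydroxyl (Ac2O, pyridine, 0 °C) gives the β-acetoxy enone F15. Corey–Bakshi–Shibata reduction of the C6 ketone (oxazaborolidine, catecholborane, −78 °C; the (S)-catalyst if the alkenyl side acts as the larger group) then gives 24.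

**Step 12.**
- What may go wrong: isomerisation of the angeloyl group to the tigloyl group while the acid is activated, and base- or heat-induced retro-aldol cleavage or C7 epimerisation of the β-hydroxy ketone.
- Fallback (activation of the alcohol instead of the acid; from 22 to 23): Mitsunobu esterification with angelic acid, PPh3 and diisopropyl azodicarboxylate in THF at 0 °C. The acid reacts only as its carboxylate and the hindered secondary hydroxyl should not be activated. No new compound is made.

**Step 3.**
- What may go wrong: poor enantiodiscrimination, because the two flanks of the carbinol in a four-membered ring differ only by the isopropyl group one carbon away; the sense could also be reversed.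
- Fallback (physical separation instead of kinetic resolution; from 6 to 8): the racemate 6 is silylated as in step 4 to give the racemic silyl ether F16, and the enantiomers are separated by preparative supercritical-fluid chromatography on a chiral stationary phase. The (2R,3S)-enantiomer is 8.

## Further compounds

F1 | step 10 | 1-[(but-3-yn-1-yloxy)methyl]-4-methoxybenzene | C#CCCOCc1ccc(OC)cc1
F2 | step 10 | (3E)-6-[(4-methoxyphenyl)methoxy]-4-methylhex-3-en-1-ol | OCC/C=C(\C)CCOCc1ccc(OC)cc1
F3 | step 10 | 1-({[(3E)-6-bromo-3-methylhex-3-en-1-yl]oxy}methyl)-4-methoxybenzene | BrCC/C=C(\C)CCOCc1ccc(OC)cc1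
F4 | step 10 | (2Z)-3-iodo-2-{(3E)-6-[(4-methoxyphenyl)methoxy]-4-methylhex-3-en-1-yl}prop-2-en-1-ol | I/C=C(/CC/C=C(\C)CCOCc1ccc(OC)cc1)CO
F5 | step 10 | tert-butyl{[(2Z)-3-iodo-2-{(3E)-6-[(4-methoxyphenyl)methoxy]-4-methylhex-3-en-1-yl}prop-2-en-1-yl]oxy}dimethylsilane | I/C=C(/CC/C=C(\C)CCOCc1ccc(OC)cc1)CO[Si](C)(C)C(C)(C)C
F6 | step 10 | (3E,7Z)-7-({[tert-butyl(dimethyl)silyl]oxy}methyl)-8-iodo-3-methylocta-3,7-dien-1-ol | I/C=C(/CC/C=C(\C)CCO)CO[Si](C)(C)C(C)(C)C
F7 | step 10 | (3E,7Z)-7-({[tert-butyl(dimethyl)silyl]oxy}methyl)-8-iodo-3-methylocta-3,7-dienal | I/C=C(/CC/C=C(\C)CC=O)CO[Si](C)(C)C(C)(C)C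
F8 | step 10 | (4R)-4-benzyl-3-[(2R,3S,5E,9Z)-9-({[tert-butyl(dimethyl)silyl]oxy}methyl)-3-hydroxy-10-iodo-5-methyl-2-(propan-2-yl)deca-5,9-dienoyl]-1,3-oxazolidin-2-one | O=C(N1[C@H](Cc2ccccc2)COC1=O)[C@H](C(C)C)[C@@H](O)C/C(C)=C/CC/C(CO[Si](C)(C)C(C)(C)C)=C/I
F9 | step 10 | (4R)-4-benzyl-3-[(2R,3S,5E,9Z)-3-{[tert-butyl(dimethyl)silyl]oxy}-9-({[tert-butyl(dimethyl)silyl]oxy}methyl)-10-iodo-5-methyl-2-(propan-2-yl)deca-5,9-dienoyl]-1,3-oxazolidin-2-one | O=C(N1[C@H](Cc2ccccc2)COC1=O)[C@H](C(C)C)[C@@H](O[Si](C)(C)C(C)(C)C)C/C(C)=C/CC/C(CO[Si](C)(C)C(C)(C)C)=C/I
F10 | step 10 | (2S,3S,5E,9Z)-3-{[tert-butyl(dimethyl)silyl]oxy}-9-({[tert-butyl(dimethyl)silyl]oxy}methyl)-10-iodo-5-methyl-2-(propan-2-yl)deca-5,9-dien-1-ol | OC[C@H](C(C)C)[C@@H](O[Si](C)(C)C(C)(C)C)C/C(C)=C/CC/C(CO[Si](C)(C)C(C)(C)C)=C/I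
F11 | step 10 | (2R,3S,5E,9Z)-3-{[tert-butyl(dimethyl)silyl]oxy}-9-({[tert-butyl(dimethyl)silyl]oxy}methyl)-10-iodo-5-methyl-2-(propan-2-yl)deca-5,9-dienal | O=C[C@H](C(C)C)[C@@H](O[Si](C)(C)C(C)(C)C)C/C(C)=C/CC/C(CO[Si](C)(C)C(C)(C)C)=C/I
F12 | step 10 | (2Z,6E,9S)-9-{[tert-butyl(dimethyl)silyl]oxy}-3-({[tert-butyl(dimethyl)silyl]oxy}methyl)-7-methyl-10-(propan-2-yl)cyclodeca-2,6-dien-1-ol (C7 as in 21, both C6 epimers) | CC(C)(C)[Si](C)(C)OC/C1=C\C(O)[C@H](C(C)C)[C@@H](O[Si](C)(C)C(C)(C)C)C/C(C)=C/CC1
F13 | step 9 | tert-butyl{[(2Z,5E)-6-bromo-2-(iodomethylidene)hept-5-en-1-yl]oxy}dimethylsilane | I/C=C(/CC/C=C(C)/Br)CO[Si](C)(C)C(C)(C)C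
F14 | step 9 | (1R,2R,3S)-1-[(1Z,5E)-6-bromo-2-({[tert-butyl(dimethyl)silyl]oxy}methyl)hepta-1,5-dien-1-yl]-3-{[tert-butyl(dimethyl)silyl]oxy}-2-(propan-2-yl)cyclobutan-1-ol | O[C@]1(/C=C(\CO[Si](C)(C)C(C)(C)C)CC/C=C(C)/Br)[C@H](C(C)C)[C@@H](O[Si](C)(C)C(C)(C)C)C1
F15 | step 13 | [(1Z,4R,5S,7E)-5-(acetyloxy)-7-methyl-3-oxo-4-(propan-2-yl)cyclodeca-1,7-dien-1-yl]methyl (2Z)-2-methylbut-2-enoate | C/C=C(/C)C(=O)OC/C1=C\C(=O)[C@H](C(C)C)[C@@H](OC(C)=O)C/C(C)=C/CC1
F0 | step 12 | none | none
F16 | step 3 | rac-(2R,3S)-3-{[tert-butyl(dimethyl)silyl]oxy}-2-(propan-2-yl)cyclobutan-1-one (racemate, one enantiomer drawn) | O=C1[C@H](C(C)C)[C@@H](O[Si](C)(C)C(C)(C)C)C1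
A1 | alternative 1 | thirteen-membered cyclic di-isopropylsilylene acetal with the C4 methylidene and the C6 vinyl group | CC(C)[Si]1(C(C)C)OCC(=C)CC/C=C(C)/C[C@H](OC(C)=O)[C@@H](C(C)C)[C@H](C=C)O1
A2 | alternative 1 | silicon-bridged ten-membered carbocycle | CC(C)[Si]1(C(C)C)OC/C2=C\[C@H](O1)[C@H](C(C)C)[C@@H](OC(C)=O)C/C(C)=C/CC2
A3 | alternative 2 | (3Z,5S,7E)-5-[(4-methoxyphenyl)methoxy]-3,7-dimethyl-1-oxacyclotrideca-3,7-dien-11-yne (thirteen-membered propargylic allylic ether) | C1#CCOC/C(C)=C\[C@@H](OCc2ccc(OC)cc2)C/C(C)=C/CC1
A4 | alternative 2 | ten-membered cycloalkynol with C7 isopropenyl | C1#C[C@H](O)[C@H](C(C)=C)[C@@H](OCc2ccc(OC)cc2)C/C(C)=C/CC1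
A5 | alternative 3 | 1-vinyl-2-(3-silyloxyprop-1-en-2-yl)cyclohexanol template carrying the C6 silyloxy, C7 isopropyl and C8 4-methoxybenzyloxy groups | C=C[C@]1(O)C[C@H](OCc2ccc(OC)cc2)[C@@H](C(C)C)[C@@H](O[Si](C)(C)C(C)(C)C)[C@H]1C(=C)CO[Si](C)(C)C(C)(C)C
A6 | alternative 3 | ten-membered (E,E)-dienyl triflate | CC(C)(C)[Si](C)(C)OC/C1=C\[C@H](O[Si](C)(C)C(C)(C)C)[C@H](C(C)C)[C@@H](OCc2ccc(OC)cc2)C/C(OS(=O)(=O)C(F)(F)F)=C/CC1
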